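**Strategy**

Everything rests on opening the ten-membered carbocycle at C1–C10 (germacranolide numbering; C12 lactone carbonyl, C13 exocyclic methylene): ring ketone C1 and tertiary carbinol C10(Me)(OH) form an α-ketol, the formal adduct of a C1 acyl anion and a C10 methyl ketone. A triazolylidene-catalysed crossed benzoin reaction forges this bond, closes the carbocycle and sets C10 in one operation. The precursor is a trans-γ-lactone (C7, C8, C11, C12, O) bearing the C1–C6 aldehyde arm on C7 and the α-acyloxy methyl ketone C9–C10 on C8, with both isobutyrates in place, C5 benzylated and C11=C13 masked as its dimethylamine adduct; indium allylation joins the arms at C6–C7 and one ozonolysis unveils both carbonyls.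

Key step: step 18

**Remarks on the chemistry**

- Numbering: C1 ketone, C2, C3, C4 (CHMe), C5 (CHOH), C6 (CH–O-isobutyryl), C7, C8 (lactone O–CH), C9 (CH–O-isobutyryl), C10 (C(Me)OH), C11, C12 (lactone C=O), C13 (=CH2). Isobutyrate means 2-methylpropanoate.
- Assumption: the target is taken as the open 1-oxo-5-hydroxy form as drawn; a transannular C1/C5 hemiketal, if it forms, would be in equilibrium with it.
- C5 is carried as a benzyl ether. An α-benzyloxy aldehyde lets indium chelate in step 14, so chelation and the butenolide reagent agree on the 5,6-syn diol; a non-chelating silyl ether would favour the 5,6-anti (Felkin) isomer. The benzyl ether also survives ozone and is removed without base, which avoids O6→O5 acyl migration.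
- The C1 aldehyde and the C10 ketone are stored as a vinyl and an isopropenyl group until step 17.
- The C11 configuration is of no consequence, since it is erased in step 20.
- (+)-Ipc2BOMe denotes the antipode made from (−)-α-pinene.

**Route**

Fragment A (C1–C6)

Step 1
Reactants: 1 pent-4-enal; 2 ethyl (triphenyl-λ5-phosphanylidene)acetate
Product: 3 ethyl (2E)-hepta-2,6-dienoate
Conditions: CH2Cl2, 25 °C
Reagents that add atoms: none
Why: Wittig olefination with a stabilised ylide should give the (E)-enoate, the isolated terminal alkene taking no part.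

Step 2
Reactants: 3 ethyl (2E)-hepta-2,6-dienoate
Product: 4 (2E)-hepta-2,6-dien-1-ol
Conditions: iBu2AlH (2.2 equiv), CH2Cl2, −78 °C; aq. potassium sodium tartrate
Reagents that add atoms: none
Why: Hydride reduction of the conjugated ester by iBu2AlH proceeds by 1,2-addition to the allylic alcohol and leaves both alkenes alone.

Step 3
Reactants: 4 (2E)-hepta-2,6-dien-1-ol
Product: 5 [(2S,3S)-3-(but-3-en-1-yl)oxiran-2-yl]methanol
Conditions: Ti(OiPr)4 (10 mol%), L-(+)-diisopropyl tartrate (12 mol%), t-BuOOH, 4 Å molecular sieves, CH2Cl2, −20 °C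
Reagents that add atoms: tert-butyl hydroperoxide, CC(C)(C)OO
Why: Sharpless asymmetric epoxidation is directed by the allylic hydroxyl, so only the 2,3-alkene reacts, and the L-(+)-tartrate ligand delivers oxygen to the face that gives the (2S,3S)-epoxide, which fixes the future C5 and prepares C4.

Step 4
Reactants: 5 [(2S,3S)-3-(but-3-en-1-yl)oxiran-2-yl]methanol
Product: 6 (2R,3R)-3-methylhept-6-ene-1,2-diol
Conditions: Me3Al (3 equiv), hexane/CH2Cl2, 0 → 25 °C
Reagents that add atoms: trimethylaluminium, C[Al](C)C
Why: Hydroxyl-directed epoxide opening by Me3Al transfers methyl to C3 of the aluminium alkoxide with SN2 inversion, which should give the 1,2-diol regioselectively and set C4 with its methyl group anti to the C5 oxygen.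

Step 5
Reactants: 6 (2R,3R)-3-methylhept-6-ene-1,2-diol
Product: 7 (4R)-4-[(2R)-hex-5-en-2-yl]-2-phenyl-1,3-dioxolane (both epimers at the acetal carbon)
Conditions: PhCH(OMe)2, camphorsulfonic acid (cat.), CH2Cl2, 25 °C
Reagents that add atoms: benzaldehyde dimethyl acetal, COC(OC)c1ccccc1
Why: Acid-catalysed transacetalisation closes the five-membered benzylidene acetal on the 1,2-diol, and the acetal carbon may be an epimeric mixture because it becomes a benzylic CH2 in the next step.

Step 6
Reactants: 7 (4R)-4-[(2R)-hex-5-en-2-yl]-2-phenyl-1,3-dioxolane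
Product: 8 (2R,3R)-2-(benzyloxy)-3-methylhept-6-en-1-ol
Conditions: iBu2AlH (3 equiv), CH2Cl2, 0 °C; aq. potassium sodium tartrate
Reagents that add atoms: none
Why: Reductive opening of the benzylidene acetal: the aluminium hydride binds the less hindered primary oxygen and cleaves that acetal C–O bond, so the benzyl group stays on the secondary C5 oxygen.

Step 7
Reactants: 8 (2R,3R)-2-(benzyloxy)-3-methylhept-6-en-1-ol
Product: 9 (2R,3R)-2-(benzyloxy)-3-methylhept-6-enal
Conditions: Dess–Martin periodinane, pyridine, CH2Cl2, 0 °C; used without storage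
Reagents that add atoms: none
Why: Dess–Martin oxidation of the primary alcohol under buffered conditions should give the α-benzyloxy aldehyde without epimerising C5.

Fragment B (C7–C13 with C9 ester)

Step 8
Reactants: 10 prop-2-en-1-ol
Product: 11 3-(methoxymethoxy)prop-1-ene
Conditions: MeOCH2Cl, iPr2NEt, CH2Cl2, 0 → 25 °C
Reagents that add atoms: chloromethyl methyl ether, COCCl
Why: O-Alkylation of the alcohol by the α-chloro ether (methoxymethyl acetal protection) provides the substrate for allylic metalation.

Step 9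
Reactants: 11 3-(methoxymethoxy)prop-1-ene; 12 2-methylprop-2-enal
Product: 14 (3S,4S)-4-(methoxymethoxy)-2-methylhexa-1,5-dien-3-ol, via the (Z)-alkoxyallyl diisopinocampheylborane 13 (not isolated)
Conditions: s-BuLi, THF, −78 °C; (+)-Ipc2BOMe; BF3·OEt2, then 12, −78 °C; NaOH, H2O2, 0 → 25 °C
Reagents that add atoms: none
Why: Asymmetric γ-alkoxyallylboration: kinetic lithiation gives the (Z)-alkoxyallyl anion, and its borane 13 adds through a chair Zimmerman–Traxler transition state in which the Z geometry gives the syn diol monoether and the isopinocampheyl groups steer the allyl unit to the Re face of the aldehyde, which sets C8 and C9.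

Step 10
Reactants: 14 (3S,4S)-4-(methoxymethoxy)-2-methylhexa-1,5-dien-3-ol; 15 2-methylpropanoyl chloride
Product: 16 (3S,4S)-4-(methoxymethoxy)-2-methylhexa-1,5-dien-3-yl 2-methylpropanoate
Conditions: pyridine, DMAP (cat.), CH2Cl2, 0 °C
Reagents that add atoms: none
Why: DMAP-catalysed acylation of the free secondary hydroxyl installs the C9 isobutyrate of the target with retention.

Step 11
Reactants: 16 (3S,4S)-4-(methoxymethoxy)-2-methylhexa-1,5-dien-3-yl 2-methylpropanoate
Product: 17 (3S,4S)-4-hydroxy-2-methylhexa-1,5-dien-3-yl 2-methylpropanoate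
Conditions: ZnBr2, n-PrSH, CH2Cl2, 0 °C
Reagents that add atoms: none
Why: Lewis acid-assisted thiolysis of the methoxymethyl acetal is fast and non-basic, so the C8 hydroxyl should be freed without migration of the neighbouring isobutyrate or ionisation of the allylic C–O bonds.

Step 12
Reactants: 17 (3S,4S)-4-hydroxy-2-methylhexa-1,5-dien-3-yl 2-methylpropanoate; 18 2-(bromomethyl)prop-2-enoic acid
Product: 19 (3S,4S)-2-methyl-3-[(2-methylpropanoyl)oxy]hexa-1,5-dien-4-yl 2-(bromomethyl)prop-2-enoate
Conditions: DCC, DMAP (5 mol%), CH2Cl2, 0 °C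
Reagents that add atoms: none
Why: Carbodiimide (Steglich) esterification acylates the C8 hydroxyl with retention, the low DMAP loading and temperature limiting SN2′ attack on the allylic bromide and acyl migration.

Step 13
Reactants: 19 (3S,4S)-2-methyl-3-[(2-methylpropanoyl)oxy]hexa-1,5-dien-4-yl 2-(bromomethyl)prop-2-enoate
Product: 20 (1S)-1-[(2S)-4-(bromomethyl)-5-oxo-2,5-dihydrofuran-2-yl]-2-methylprop-2-en-1-yl 2-methylpropanoate
Conditions: second-generation Grubbs catalyst RuCl2(=CHPh)(H2IMes)(PCy3) (5 mol%), CH2Cl2 (0.01 M), 40 °C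
Reagents that add atoms: none
Why: Ring-closing metathesis between the vinyl group and the acrylate alkene closes the butenolide (C7=C11) with loss of ethene, while the isopropenyl group stays out because it could only form a tetrasubstituted alkene.

Union, unveiling, ring closure and end game

Step 14
Reactants: 20 (bromomethyl)butenolide; 9 (2R,3R)-2-(benzyloxy)-3-methylhept-6-enal
Product: 21 (1S)-1-[(2S,3R)-3-[(1R,2R,3R)-2-(benzyloxy)-1-hydroxy-3-methylhept-6-en-1-yl]-4-methylidene-5-oxooxolan-2-yl]-2-methylprop-2-en-1-yl 2-methylpropanoate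
Conditions: In powder, THF/H2O (1:1), 25 °C
Reagents that add atoms: none
Why: Barbier-type indium allylation: the allylindium formed from 20 attacks the aldehyde with its γ-carbon C7 through a chair transition state on the butenolide face anti to the C8 side chain (C7/C8 trans), the ring-fixed E-type allyl geometry gives the C6/C7 relationship of the target, and α-chelation of indium by the C5 benzyloxy group (Cram chelate) selects the same aldehyde face, so C6 and C7 should be set in a matched sense while C11=C13 is formed.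

Step 15
Reactants: 21 C6 alcohol; 15 2-methylpropanoyl chloride
Product: 22 (1R,2R,3R)-2-(benzyloxy)-3-methyl-1-[(2S,3R)-4-methylidene-2-[(1S)-2-methyl-1-[(2-methylpropanoyl)oxy]prop-2-en-1-yl]-5-oxooxolan-3-yl]hept-6-en-1-yl 2-methylpropanoate
Conditions: pyridine, DMAP (cat.), CH2Cl2, 0 → 25 °C
Reagents that add atoms: none
Why: DMAP-catalysed acylation esterifies the C6 hydroxyl with retention, and fast acylation under weakly basic conditions should outrun translactonisation of this hydroxyl onto C12.

Step 16
Reactants: 22 diester; 23 dimethylamine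
Product: 24 (1R,2R,3R)-2-(benzyloxy)-1-[(2S,3R,4R)-4-[(dimethylamino)methyl]-2-[(1S)-2-methyl-1-[(2-methylpropanoyl)oxy]prop-2-en-1-yl]-5-oxooxolan-3-yl]-3-methylhept-6-en-1-yl 2-methylpropanoate
Conditions: Me2NH (2 M in THF, 3 equiv), THF, 0 → 25 °C
Reagents that add atoms: none
Why: Aza-Michael addition of the secondary amine to the α-methylene lactone masks C11=C13, protonation of the enolate should place the aminomethyl group trans to the C7 substituent (new C11 centre, erased in step 20), and the hindered isobutyrates should resist aminolysis.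

Step 17
Reactants: 24 amine-masked diene
Product: 25 (1R,2R,3R)-2-(benzyloxy)-1-[(2S,3R,4R)-4-[(dimethylamino)methyl]-2-[(1R)-1-[(2-methylpropanoyl)oxy]-2-oxopropyl]-5-oxooxolan-3-yl]-3-methyl-6-oxohexyl 2-methylpropanoate (seco aldehyde–methyl ketone, precursor of the key step)
Conditions: TsOH·H2O (1.05 equiv), CH2Cl2/MeOH, −78 °C; O3 (Sudan Red 7B end point); Me2S, −78 → 25 °C; aq. NaHCO3
Reagents that add atoms: ozone, [O-][O+]=O
Why: Ozonolysis with reductive work-up cleaves the vinyl and the isopropenyl group to the C1 aldehyde and the C10 methyl ketone in one operation, the amine being shielded from ozone as its ammonium tosylate and the benzyl ether and esters being inert at −78 °C.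

Step 18
Reactants: 25 seco aldehyde–methyl ketone
Product: 26 (4R,5R,6R,7R,8S,9R,10R,11R)-5-(benzyloxy)-13-(dimethylamino)-10-hydroxy-6,9-bis[(2-methylpropanoyl)oxy]-1-oxogermacran-12,8-olide (ten-membered α-ketol)
Conditions: cis-2-(pentafluorophenyl)-5a,10b-dihydro-4H,6H-indeno[2,1-b][1,2,4]triazolo[4,3-d][1,4]oxazin-2-ium tetrafluoroborate (30 mol%) as the single, matched enantiomer, Et3N (30 mol%), CH2Cl2, 30 °C, 25 added by syringe pump over 24 h (final 1 mM)
Reagents that add atoms: none
Why: Proposed new method: the carbene freed from the triazolium salt by Et3N adds to the unhindered C1 aldehyde, proton transfer gives the nucleophilic enaminol, this attacks the C10 ketone (activated by its α-acyloxy group) and collapse of the adduct returns the carbene and the α-ketol; the closest known reaction type is the carbene-catalysed intramolecular crossed aldehyde–ketone benzoin reaction that gives five- and six-membered tertiary α-ketols, here extended to a ten-membered ring. The carbocycle closes by 10-exo-trig addition to the C10 carbonyl. The new centre C10 is controlled by the adjacent C9 acyloxy stereocentre: in the Felkin–Anh/Cornforth arrangement with the C9–O bond anti to the incoming C1, attack falls on the Si face of C10 and gives the required 10R carbinol, and the chiral pocket of the chosen catalyst antipode is meant to reinforce this. Chemoselectivity rests on the aldehyde being the only group able to form the acyl anion equivalent and on the ketone being the only acceptor once C11=C13 is masked (no Stetter addition), while only weak amine bases are present, which should spare the epimerisable C9 centre and the lactone oxygen β to the ketone. Ring closure must outrun intermolecular homo-benzoin coupling, which slow addition at about 1 mM and the turn imposed by the trans-lactone and the contiguous C5–C9 substituents should secure.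

Step 19
Reactants: 26 ten-membered α-ketol
Product: 27 (4R,5R,6R,7R,8S,9R,10R,11R)-13-(dimethylamino)-5,10-dihydroxy-6,9-bis[(2-methylpropanoyl)oxy]-1-oxogermacran-12,8-olide
Conditions: H2 (1 atm), Pd(OH)2/C, EtOAc/AcOH (20:1), 25 °C
Reagents that add atoms: none
Why: Catalytic hydrogenolysis cleaves the benzyl ether to the C5 hydroxyl under non-basic conditions that should preclude acyl migration, acetic acid keeps the amine protonated so that it does not poison the catalyst, and no alkene is present because C11=C13 is still masked.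

Step 20
Reactants: 27 amino diol
Product: 29 (4R,5R,6R,7R,8S,9R,10R)-5,10-dihydroxy-6,9-bis[(2-methylpropanoyl)oxy]-1-oxogermacr-11(13)-en-12,8-olide (CNP0396108.1), via the trimethylammonium iodide 28 (not isolated)
Conditions: MeI, THF, 25 °C; then aq. NaHCO3, EtOAc, 25 °C
Reagents that add atoms: iodomethane, CI (its methyl group enters 28 only)
Why: N-Methylation (Menshutkin quaternisation) followed by E1cB retro-Michael elimination of trimethylamine under bicarbonate restores C11=C13 and erases C11, the base being too weak to harm the esters or the α-ketol.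

**Compound list**

1 | pent-4-enal | C=CCCC=O | starting material
2 | ethyl (triphenyl-λ5-phosphanylidene)acetate | CCOC(=O)C=P(c1ccccc1)(c1ccccc1)c1ccccc1 | starting material
3 | ethyl (2E)-hepta-2,6-dienoate | CCOC(=O)/C=C/CCC=C | intermediate
4 | (2E)-hepta-2,6-dien-1-ol | OC/C=C/CCC=C | intermediate
5 | [(2S,3S)-3-(but-3-en-1-yl)oxiran-2-yl]methanol | OC[C@@H]1O[C@H]1CCC=C | intermediate
6 | (2R,3R)-3-methylhept-6-ene-1,2-diol | OC[C@H](O)[C@H](C)CCC=C | intermediate
7 | (4R)-4-[(2R)-hex-5-en-2-yl]-2-phenyl-1,3-dioxolane, acetal carbon unassigned | O1C[C@H](OC1c2ccccc2)[C@H](C)CCC=C | intermediate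
8 | (2R,3R)-2-(benzyloxy)-3-methylhept-6-en-1-ol | OC[C@H](OCc1ccccc1)[C@H](C)CCC=C | intermediate
9 | (2R,3R)-2-(benzyloxy)-3-methylhept-6-enal | O=C[C@H](OCc1ccccc1)[C@H](C)CCC=C | intermediate
10 | prop-2-en-1-ol | C=CCO | starting material
11 | 3-(methoxymethoxy)prop-1-ene | C=CCOCOC | intermediate
12 | 2-methylprop-2-enal | CC(=C)C=O | starting material
13 | [(2Z)-3-(methoxymethoxy)prop-2-en-1-yl]diisopinocampheylborane, isopinocampheyl groups from (−)-α-pinene | COCO/C=C\CB([C@H]1C[C@H]2C[C@@H]([C@@H]1C)C2(C)C)[C@H]1C[C@H]2C[C@@H]([C@@H]1C)C2(C)C | intermediate (not isolated)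
14 | (3S,4S)-4-(methoxymethoxy)-2-methylhexa-1,5-dien-3-ol | COCO[C@H]([C@@H](O)C(C)=C)C=C | intermediate
15 | 2-methylpropanoyl chloride | CC(C)C(Cl)=O | starting material
16 | (3S,4S)-4-(methoxymethoxy)-2-methylhexa-1,5-dien-3-yl 2-methylpropanoate | COCO[C@H]([C@@H](OC(=O)C(C)C)C(C)=C)C=C | intermediate
17 | (3S,4S)-4-hydroxy-2-methylhexa-1,5-dien-3-yl 2-methylpropanoate | O[C@H]([C@@H](OC(=O)C(C)C)C(C)=C)C=C | intermediate
18 | 2-(bromomethyl)prop-2-enoic acid | OC(=O)C(=C)CBr | starting material
19 | (3S,4S)-2-methyl-3-[(2-methylpropanoyl)oxy]hexa-1,5-dien-4-yl 2-(bromomethyl)prop-2-enoate | C=C(CBr)C(=O)O[C@H]([C@@H](OC(=O)C(C)C)C(C)=C)C=C | intermediate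
20 | (1S)-1-[(2S)-4-(bromomethyl)-5-oxo-2,5-dihydrofuran-2-yl]-2-methylprop-2-en-1-yl 2-methylpropanoate | O=C1O[C@H]([C@@H](OC(=O)C(C)C)C(C)=C)C=C1CBr | intermediate
21 | (1S)-1-[(2S,3R)-3-[(1R,2R,3R)-2-(benzyloxy)-1-hydroxy-3-methylhept-6-en-1-yl]-4-methylidene-5-oxooxolan-2-yl]-2-methylprop-2-en-1-yl 2-methylpropanoate | C=C1C(=O)O[C@H]([C@@H](OC(=O)C(C)C)C(C)=C)[C@H]1[C@@H](O)[C@H](OCc2ccccc2)[C@H](C)CCC=C | intermediate
22 | (1R,2R,3R)-2-(benzyloxy)-3-methyl-1-[(2S,3R)-4-methylidene-2-[(1S)-2-methyl-1-[(2-methylpropanoyl)oxy]prop-2-en-1-yl]-5-oxooxolan-3-yl]hept-6-en-1-yl 2-methylpropanoate | C=C1C(=O)O[C@H]([C@@H](OC(=O)C(C)C)C(C)=C)[C@H]1[C@@H](OC(=O)C(C)C)[C@H](OCc2ccccc2)[C@H](C)CCC=C | intermediate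
23 | dimethylamine | CNC | starting material
24 | (1R,2R,3R)-2-(benzyloxy)-1-[(2S,3R,4R)-4-[(dimethylamino)methyl]-2-[(1S)-2-methyl-1-[(2-methylpropanoyl)oxy]prop-2-en-1-yl]-5-oxooxolan-3-yl]-3-methylhept-6-en-1-yl 2-methylpropanoate | CN(C)C[C@@H]1C(=O)O[C@H]([C@@H](OC(=O)C(C)C)C(C)=C)[C@H]1[C@@H](OC(=O)C(C)C)[C@H](OCc2ccccc2)[C@H](C)CCC=C | intermediate
25 | (1R,2R,3R)-2-(benzyloxy)-1-[(2S,3R,4R)-4-[(dimethylamino)methyl]-2-[(1R)-1-[(2-methylpropanoyl)oxy]-2-oxopropyl]-5-oxooxolan-3-yl]-3-methyl-6-oxohexyl 2-methylpropanoate | CN(C)C[C@@H]1C(=O)O[C@H]([C@@H](OC(=O)C(C)C)C(C)=O)[C@H]1[C@@H](OC(=O)C(C)C)[C@H](OCc2ccccc2)[C@H](C)CCC=O | intermediate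
26 | (4R,5R,6R,7R,8S,9R,10R,11R)-5-(benzyloxy)-13-(dimethylamino)-10-hydroxy-6,9-bis[(2-methylpropanoyl)oxy]-1-oxogermacran-12,8-olide | CN(C)C[C@@H]1C(=O)O[C@H]2[C@H]1[C@@H](OC(=O)C(C)C)[C@H](OCc3ccccc3)[C@H](C)CCC(=O)[C@](C)(O)[C@@H]2OC(=O)C(C)C | intermediate
27 | (4R,5R,6R,7R,8S,9R,10R,11R)-13-(dimethylamino)-5,10-dihydroxy-6,9-bis[(2-methylpropanoyl)oxy]-1-oxogermacran-12,8-olide | CN(C)C[C@@H]1C(=O)O[C@H]2[C@H]1[C@@H](OC(=O)C(C)C)[C@H](O)[C@H](C)CCC(=O)[C@](C)(O)[C@@H]2OC(=O)C(C)C | intermediate
28 | N,N,N-trimethylammonium iodide of 27 (13-trimethylammonio derivative) | C[N+](C)(C)C[C@@H]1C(=O)O[C@H]2[C@H]1[C@@H](OC(=O)C(C)C)[C@H](O)[C@H](C)CCC(=O)[C@](C)(O)[C@@H]2OC(=O)C(C)C.[I-] | intermediate (not isolated)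
29 | (4R,5R,6R,7R,8S,9R,10R)-5,10-dihydroxy-6,9-bis[(2-methylpropanoyl)oxy]-1-oxogermacr-11(13)-en-12,8-olide, CNP0396108.1 | C=C1C(=O)O[C@H]2[C@H]1[C@@H](OC(=O)C(C)C)[C@H](O)[C@H](C)CCC(=O)[C@](C)(O)[C@@H]2OC(=O)C(C)C | target

**Step count and risks**

Total step count: 20. Longest linear sequence: 14 steps (steps 1–7, then 14–20).

Steps most likely to fail:

1. Step 18 (Proposed new method).
   - What may go wrong: intermolecular homo-benzoin coupling of the C1 aldehyde may outpace the medium-ring closure. Ring strain may reverse the closure by retro-benzoin. The C10 face may be attacked unselectively even when catalyst and C9 control are matched. The amine may cause epimerisation at C9 or β-elimination of the lactone oxygen.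
   - Fallback by known chemistry, setting out from 24 and returning at 26: the amine adduct 24, protonated with TsOH, is submitted to ring-closing metathesis between its vinyl and isopropenyl groups (second-generation Hoveyda–Grubbs catalyst RuCl2(=CH-C6H4-2-OiPr)(H2IMes), toluene, 80 °C, 1 mM). This should give the (1Z)-5-(benzyloxy)-13-(dimethylamino)-6,9-bis[(2-methylpropanoyl)oxy]germacr-1(10)-en-12,8-olide F1. Dihydroxylation with OsO4 (cat.) and N-methylmorpholine N-oxide, expected on the exposed outer face of the ring alkene, gives the 1,10-diol F2; the C1 configuration is of no consequence, that at C10 would have to be confirmed. Parikh–Doering oxidation (SO3·pyridine, DMSO, iPr2NEt) of the secondary C1 hydroxyl then gives 26.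

2. Step 14.
   - What may go wrong: facial selectivity on the α-benzyloxy aldehyde may erode if indium chelation is not maintained in the closed transition state. The allylindium may be protonated by water. The free C6 hydroxyl of the product may translactonise onto C12.
   - Fallback, setting out from 20 and 9 and returning at 22: if attack on the other aldehyde face prevails, the C6-epimeric alcohol F3 is isolated and esterified with 2-methylpropanoic acid under Mitsunobu conditions (PPh3, diisopropyl azodicarboxylate, toluene, 0 → 25 °C). The inversion at C6 delivers the diester 22 directly, by-passing 21.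

3. Step 19.
   - What may go wrong: hydrogenolysis of the hindered C5 benzyl ether may be slow or incomplete with the amine poisoning the catalyst, and the isobutyryl group may migrate from O6 to O5 on prolonged exposure.
   - Fallback, setting out from 26 and returning at 29: the order is reversed and no hydrogen is used. 26 is quaternised with MeI to the trimethylammonium iodide F4, and aqueous NaHCO3 eliminates trimethylamine to give the 5-O-benzyl ether of the target F5. BCl3 with pentamethylbenzene as cation scavenger (CH2Cl2, −78 °C) then cleaves the benzyl ether to 29.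

Further compounds
F1 | step 18 | (1Z)-5-(benzyloxy)-13-(dimethylamino)-6,9-bis[(2-methylpropanoyl)oxy]germacr-1(10)-en-12,8-olide | CN(C)C[C@@H]1C(=O)O[C@H]2[C@H]1[C@@H](OC(=O)C(C)C)[C@H](OCc3ccccc3)[C@H](C)CC/C=C(C)\[C@@H]2OC(=O)C(C)C
F2 | step 18 | 5-(benzyloxy)-13-(dimethylamino)-1,10-dihydroxy-6,9-bis[(2-methylpropanoyl)oxy]germacran-12,8-olide (10S, C10 geometry as in 26) | CN(C)C[C@@H]1C(=O)O[C@H]2[C@H]1[C@@H](OC(=O)C(C)C)[C@H](OCc3ccccc3)[C@H](C)CC[C@H](O)[C@](C)(O)[C@@H]2OC(=O)C(C)C
F3 | step 14 | C6 epimer of 21, (1S)-1-[(2S,3R)-3-[(1S,2R,3R)-2-(benzyloxy)-1-hydroxy-3-methylhept-6-en-1-yl]-4-methylidene-5-oxooxolan-2-yl]-2-methylprop-2-en-1-yl 2-methylpropanoate | C=C1C(=O)O[C@H]([C@@H](OC(=O)C(C)C)C(C)=C)[C@H]1[C@H](O)[C@H](OCc2ccccc2)[C@H](C)CCC=C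
F4 | step 19 | N,N,N-trimethylammonium iodide of 26 | C[N+](C)(C)C[C@@H]1C(=O)O[C@H]2[C@H]1[C@@H](OC(=O)C(C)C)[C@H](OCc3ccccc3)[C@H](C)CCC(=O)[C@](C)(O)[C@@H]2OC(=O)C(C)C.[I-]
F5 | step 19 | 5-O-benzyl ether of 29 | C=C1C(=O)O[C@H]2[C@H]1[C@@H](OC(=O)C(C)C)[C@H](OCc3ccccc3)[C@H](C)CCC(=O)[C@](C)(O)[C@@H]2OC(=O)C(C)C
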